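**Retrosynthetic overview**
1. Target 35 ⇐ late O9 acetylation, O8 angeloylation and C3 desilylation of an 8,9-diol lactone; the α-methylene γ-lactone ⇐ 6-hydroxy-7-isopropenyl carbocycle 21 (hydroboration, oxidative lactonisation, selenoxide elimination).
2. Key step: ten-membered carbocycle 21 ⇐ 13-membered diallyl ether 19 by [2,3]-Wittig ring contraction, which forms C6–C7 and sets C6 and C7.
3. 19 ⇐ bis-allylic diol 16 (macro-etherification) ⇐ Z-selective Wittig union at C1=C10 of C1–C6 phosphonium salt 8 with C7–C10 methyl-ketone hemiketal 10, then (E)-Wittig extension at C7.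
4. 8 ⇐ (S)-α-hydroxy-γ-butyrolactone (supplies C3); 10 ⇐ 2,3-O-isopropylidene-D-erythronolactone (supplies C8 and C9).
5. Ring order: 13-membered cyclic ether, then ten-membered carbocycle by ring contraction, then the γ-lactone.

Assumption: atom labels C1–C15 are the germacrane positions of the target (ring C1–C10, lactone carbons C11–C13, C14 on C10, C15 on C4); TBS = tert-butyldimethylsilyl; all reagents are commercial.

**Step 1**
Reactants: 1 (S)-α-hydroxy-γ-butyrolactone
Product: 2 (S)-α-(TBS-oxy)-γ-butyrolactone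
Conditions: TBSCl, imidazole, DMF, rt
Reagents that add atoms: tert-butyldimethylsilyl chloride, CC(C)(C)[Si](C)(C)Cl
Why: Silyl ether formation masks the future C3 hydroxyl for the whole route and leaves the bought (S) stereocentre untouched.

**Step 2**
Reactants: 2 (S)-α-(TBS-oxy)-γ-butyrolactone; 3 methyllithium
Product: 4 (3S)-3-(TBS-oxy)-5-hydroxypentan-2-one
Conditions: MeLi (1.05 equiv), THF, −78 °C; aq. NH4Cl
Reagents that add atoms: methyllithium 3, [Li]C
Why: Nucleophilic addition of MeLi to the lactone stops at the tetrahedral lithium hemiketal at −78 °C, which gives the methyl ketone (C4 with C15) on work-up without epimerising the adjacent centre.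

**Step 3**
Reactants: 4 (3S)-3-(TBS-oxy)-5-hydroxypentan-2-one; 5 tert-butyl (triphenylphosphoranylidene)acetate
Product: 6 tert-butyl (2E,4S)-4-(TBS-oxy)-6-hydroxy-3-methylhex-2-enoate
Conditions: toluene, 100 °C
Reagents that add atoms: tert-butyl (triphenylphosphoranylidene)acetate 5, CC(C)(C)OC(=O)C=P(c1ccccc1)(c1ccccc1)c1ccccc1
Why: Wittig olefination with a stabilised ylide places the ester trans to the bulky CH(OTBS) branch, giving the (E)-C4=C5 alkene under neutral conditions that do not epimerise C3.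

**Step 4**
Reactants: 6 tert-butyl (2E,4S)-4-(TBS-oxy)-6-hydroxy-3-methylhex-2-enoate
Product: 7 tert-butyl (2E,4S)-4-(TBS-oxy)-6-iodo-3-methylhex-2-enoate
Conditions: I2, PPh3, imidazole, CH2Cl2, 0 °C to rt
Reagents that add atoms: iodine, [I][I]
Why: Appel iodination converts the primary alcohol into the iodide under near-neutral conditions tolerated by the silyl ether and the tert-butyl ester.

**Step 5**
Reactants: 7 tert-butyl (2E,4S)-4-(TBS-oxy)-6-iodo-3-methylhex-2-enoate
Product: 8 C1–C6 triphenylphosphonium iodide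
Conditions: PPh3, MeCN, 80 °C
Reagents that add atoms: triphenylphosphine, c1ccc(cc1)P(c1ccccc1)c1ccccc1
Why: SN2 quaternisation of triphenylphosphine by the unhindered primary iodide gives the Wittig salt.

**Step 6**
Reactants: 9 2,3-O-isopropylidene-D-erythronolactone; 3 methyllithium
Product: 10 1-deoxy-3,4-O-isopropylidene-D-erythro-pent-2-ulofuranose
Conditions: MeLi (1.1 equiv), THF, −78 °C; aq. NH4Cl
Reagents that add atoms: methyllithium 3, [Li]C
Why: Addition of MeLi to the lactone gives the stable bicyclic hemiketal (masked methyl ketone, C10 with C14) and leaves the two bought stereocentres (future C9 and C8) untouched.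

**Step 7**
Reactants: 8 C1–C6 triphenylphosphonium iodide; 10 1-deoxy-3,4-O-isopropylidene-D-erythro-pent-2-ulofuranose
Product: 12 (6Z)-dienoate alcohol (tert-butyl ester at C6 and CH2OH at C7), via phosphorus ylide 11 (not isolated)
Conditions: 8, KN(SiMe3)2, THF, −78 °C; then potassium alkoxide of 10 (KN(SiMe3)2), −78 to 0 °C; aq. NH4Cl
Reagents that add atoms: none
Why: Z-selective Wittig olefination of an α-alkoxy methyl ketone (released from the hemiketal alkoxide) by a salt-free non-stabilised ylide puts the ylide chain cis to the alkoxy-bearing C9 and so sets the (Z)-C1=C10 alkene, while the tert-butyl ester resists ylide and alkoxide.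

**Step 8**
Reactants: 12 (6Z)-dienoate alcohol; 13 ethyl 2-(triphenylphosphoranylidene)propanoate
Product: 15 tert-butyl ethyl bis-enoate, via aldehyde 14 (not isolated)
Conditions: Dess–Martin periodinane, NaHCO3, CH2Cl2, 0 °C to rt; then 13, rt
Reagents that add atoms: ethyl 2-(triphenylphosphoranylidene)propanoate 13, CCOC(=O)C(C)=P(c1ccccc1)(c1ccccc1)c1ccccc1
Why: Dess–Martin oxidation gives the α-alkoxy aldehyde, which is trapped in the same pot by an (E)-selective Wittig reaction with a stabilised ylide before C8 can epimerise, so the ester carbon (future C12) lies trans to C8.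

**Step 9**
Reactants: 15 tert-butyl ethyl bis-enoate
Product: 16 bis-allylic diol (C6–OH and C12–OH)
Conditions: i-Bu2AlH (6 equiv), CH2Cl2, −78 to 0 °C; Rochelle salt
Reagents that add atoms: none
Why: 1,2-Hydride reduction of both conjugated esters gives the two primary allylic alcohols without touching the alkenes, the silyl ether or the acetonide.

**Step 10**
Reactants: 16 bis-allylic diol
Product: 19 13-membered diallyl ether (O bridging C6 and C12), via C12 monotosylate 17 (not isolated), via C6 monotosylate 18 (not isolated)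
Conditions: NaH (4 equiv), THF, rt; TsCl (1.05 equiv) by syringe pump, 2 mM, rt to 45 °C
Reagents that add atoms: none
Why: Monosulfonylation of either alkoxide followed by intramolecular Williamson etherification (SN2 of the other alkoxide on the allylic tosylate at high dilution) gives the same cyclic ether from both regioisomeric tosylates.

**Step 11**
Reactants: 19 13-membered diallyl ether
Product: 21 6-hydroxy-7-isopropenyl ten-membered carbocycle, via C6-lithiated ether 20 (not isolated)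
Conditions: n-BuLi (3 equiv), THF, −78 to −20 °C; aq. NH4Cl
Reagents that add atoms: none
Why: [2,3]-Wittig rearrangement (sigmatropic ring contraction): lithiation at the less hindered ether CH2 (C6) gives an allyllithium whose carbanion carbon bonds to C7 through a five-membered envelope transition state, the (E)-C7=C11 geometry giving the 6,7-anti (trans) product and allylic 1,3-strain at C8 (H-8 eclipsing the alkene) directing attack anti to the C8–O bond, which sets 6R and 7S under control of the bought C8 centre.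

**Step 12**
Reactants: 21 6-hydroxy-7-isopropenyl ten-membered carbocycle
Product: 23 6,12-diol (C11 epimers), via C12 alkylborane 22 (not isolated)
Conditions: 9-BBN (3 equiv), THF, 0 °C to rt; then NaOH, H2O2, 0 °C
Reagents that add atoms: hydrogen peroxide, OO
Why: Hydroboration–oxidation with bulky 9-BBN selects the 1,1-disubstituted isopropenyl alkene over the two trisubstituted ring alkenes and places the hydroxyl on the terminal carbon (C12), the new C11 centre being erased in step 14.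

**Step 13**
Reactants: 23 6,12-diol
Product: 26 α-methyl trans-fused γ-lactone (C11 epimers), via hydroxy aldehyde 24 (not isolated), via lactol 25 (not isolated)
Conditions: TEMPO (2,2,6,6-tetramethylpiperidin-1-oxyl, 0.2 equiv), PhI(OAc)2 (2.5 equiv), CH2Cl2, rt
Reagents that add atoms: none
Why: Oxidative lactonisation: the oxoammonium oxidant takes the primary alcohol to the aldehyde faster than it touches the secondary C6 alcohol, the aldehyde closes onto O6 and the lactol is oxidised on to the lactone.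

**Step 14**
Reactants: 26 α-methyl trans-fused γ-lactone
Product: 29 α-methylene γ-lactone (8,9-acetonide and 3-O-TBS), via selenide 27 (not isolated), via selenoxide 28 (not isolated)
Conditions: LiN(i-Pr)2, THF, −78 °C; PhSeBr, −78 °C; then H2O2, pyridine, CH2Cl2, 0 °C to rt
Reagents that add atoms: none
Why: α-Selenenylation of the lactone enolate followed by selenoxide syn-elimination (Grieco-type α-methylenation): in the trans-fused lactone selenium enters anti to H-7, so elimination can only go toward the methyl group and gives the exocyclic methylene.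

**Step 15**
Reactants: 29 α-methylene γ-lactone (8,9-acetonide and 3-O-TBS)
Product: 30 8,9-diol
Conditions: AcOH–H2O (4:1), 40 °C
Reagents that add atoms: none
Why: Mild acid-catalysed acetal hydrolysis removes the isopropylidene group while the more acid-stable secondary TBS ether survives.

**Step 16**
Reactants: 30 8,9-diol; 31 acetic anhydride
Product: 32 9-O-acetate with free 8-OH
Conditions: Ac2O (1.1 equiv), pyridine, CH2Cl2, −20 to 0 °C
Reagents that add atoms: acetic anhydride 31, CC(=O)OC(C)=O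
Why: Kinetic monoacylation: the allylic C9 hydroxyl next to the flat sp2 C10 is less hindered than the C8 hydroxyl flanked by C7 and C9, so one equivalent of anhydride without acyl-transfer catalyst acetylates O9.

**Step 17**
Reactants: 32 9-O-acetate with free 8-OH; 33 angelic acid
Product: 34 9-O-acetyl-8-O-angeloyl-3-O-TBS lactone
Conditions: 33, 2,4,6-trichlorobenzoyl chloride, Et3N, toluene, rt; then 32, 75 °C
Reagents that add atoms: angelic acid 33, C/C=C(/C)C(=O)O
Why: Yamaguchi-type esterification through the mixed 2,4,6-trichlorobenzoic anhydride acylates the hindered C8 hydroxyl without isomerising the (Z)-angeloyl group to tigloyl.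

**Step 18**
Reactants: 34 9-O-acetyl-8-O-angeloyl-3-O-TBS lactone
Product: 35 target CNP0265116.1
Conditions: HF·pyridine, pyridine, THF, 0 °C to rt
Reagents that add atoms: none
Why: Fluoride-mediated desilylation under buffered conditions frees the C3 hydroxyl without touching the two esters or the α-methylene lactone.

**Compound list**
1 | (S)-α-hydroxy-γ-butyrolactone, (3S)-3-hydroxyoxolan-2-one | O=C1OCC[C@@H]1O | starting material
2 | (3S)-3-[(tert-butyldimethylsilyl)oxy]oxolan-2-one | O=C1OCC[C@@H]1O[Si](C)(C)C(C)(C)C | intermediate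
3 | methyllithium | [Li]C | starting material
4 | (3S)-3-[(tert-butyldimethylsilyl)oxy]-5-hydroxypentan-2-one (in equilibrium with its cyclic hemiketal) | CC(=O)[C@@H](O[Si](C)(C)C(C)(C)C)CCO | intermediate
5 | tert-butyl (triphenylphosphoranylidene)acetate | CC(C)(C)OC(=O)C=P(c1ccccc1)(c1ccccc1)c1ccccc1 | starting material
6 | tert-butyl (2E,4S)-4-[(tert-butyldimethylsilyl)oxy]-6-hydroxy-3-methylhex-2-enoate | CC(C)(C)OC(=O)/C=C(\C)[C@@H](O[Si](C)(C)C(C)(C)C)CCO | intermediate
7 | tert-butyl (2E,4S)-4-[(tert-butyldimethylsilyl)oxy]-6-iodo-3-methylhex-2-enoate | CC(C)(C)OC(=O)/C=C(\C)[C@@H](O[Si](C)(C)C(C)(C)C)CCI | intermediate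
8 | [(3S,4E)-6-tert-butoxy-3-[(tert-butyldimethylsilyl)oxy]-4-methyl-6-oxohex-4-en-1-yl]triphenylphosphonium iodide | CC(C)(C)OC(=O)/C=C(\C)[C@@H](O[Si](C)(C)C(C)(C)C)CC[P+](c1ccccc1)(c1ccccc1)c1ccccc1.[I-] | intermediate
9 | 2,3-O-isopropylidene-D-erythronolactone, (3aR,6aR)-2,2-dimethyldihydrofuro[3,4-d][1,3]dioxol-4(3aH)-one | O=C1OC[C@H]2OC(C)(C)O[C@@H]12 | starting material
10 | 1-deoxy-3,4-O-isopropylidene-D-erythro-pent-2-ulofuranose, (3aR,6aR)-2,2,4-trimethyltetrahydrofuro[3,4-d][1,3]dioxol-4-ol (anomer mixture) | CC1(O)OC[C@H]2OC(C)(C)O[C@@H]12 | intermediate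
11 | tert-butyl (2E,4S)-4-[(tert-butyldimethylsilyl)oxy]-3-methyl-6-(triphenylphosphoranylidene)hex-2-enoate | CC(C)(C)OC(=O)/C=C(\C)[C@@H](O[Si](C)(C)C(C)(C)C)CC=P(c1ccccc1)(c1ccccc1)c1ccccc1 | intermediate
12 | tert-butyl (2E,4S,6Z)-4-[(tert-butyldimethylsilyl)oxy]-7-[(4S,5R)-5-(hydroxymethyl)-2,2-dimethyl-1,3-dioxolan-4-yl]-3-methylocta-2,6-dienoate | CC(C)(C)OC(=O)/C=C(\C)[C@@H](O[Si](C)(C)C(C)(C)C)C/C=C(/C)[C@@H]1OC(C)(C)O[C@@H]1CO | intermediate
13 | ethyl 2-(triphenylphosphoranylidene)propanoate | CCOC(=O)C(C)=P(c1ccccc1)(c1ccccc1)c1ccccc1 | starting material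
14 | tert-butyl (2E,4S,6Z)-4-[(tert-butyldimethylsilyl)oxy]-7-[(4S,5S)-5-formyl-2,2-dimethyl-1,3-dioxolan-4-yl]-3-methylocta-2,6-dienoate | CC(C)(C)OC(=O)/C=C(\C)[C@@H](O[Si](C)(C)C(C)(C)C)C/C=C(/C)[C@@H]1OC(C)(C)O[C@@H]1C=O | intermediate
15 | tert-butyl (2E,4S,6Z)-4-[(tert-butyldimethylsilyl)oxy]-7-[(4S,5R)-5-[(1E)-3-ethoxy-2-methyl-3-oxoprop-1-en-1-yl]-2,2-dimethyl-1,3-dioxolan-4-yl]-3-methylocta-2,6-dienoate | CC(C)(C)OC(=O)/C=C(\C)[C@@H](O[Si](C)(C)C(C)(C)C)C/C=C(/C)[C@@H]1OC(C)(C)O[C@@H]1/C=C(\C)C(=O)OCC | intermediate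
16 | (2E,4S,6Z)-4-[(tert-butyldimethylsilyl)oxy]-7-[(4S,5R)-5-[(1E)-3-hydroxy-2-methylprop-1-en-1-yl]-2,2-dimethyl-1,3-dioxolan-4-yl]-3-methylocta-2,6-dien-1-ol | OC/C=C(\C)[C@@H](O[Si](C)(C)C(C)(C)C)C/C=C(/C)[C@@H]1OC(C)(C)O[C@@H]1/C=C(\C)CO | intermediate
17 | diol 16 with the 2-methylallylic hydroxyl (C12–OH) converted into its p-toluenesulfonate | OC/C=C(\C)[C@@H](O[Si](C)(C)C(C)(C)C)C/C=C(/C)[C@@H]1OC(C)(C)O[C@@H]1/C=C(\C)COS(=O)(=O)c1ccc(C)cc1 | intermediate
18 | diol 16 with the C6 hydroxyl converted into its p-toluenesulfonate | Cc1ccc(cc1)S(=O)(=O)OC/C=C(\C)[C@@H](O[Si](C)(C)C(C)(C)C)C/C=C(/C)[C@@H]1OC(C)(C)O[C@@H]1/C=C(\C)CO | intermediate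
19 | (3E,5R,6S,7Z,10S,11E)-10-[(tert-butyldimethylsilyl)oxy]-5,6-(isopropylidenedioxy)-3,7,11-trimethyl-1-oxacyclotrideca-3,7,11-triene (O1 bridges germacrane C12 and C6) | O1C/C=C(\C)[C@@H](O[Si](C)(C)C(C)(C)C)C/C=C(/C)[C@@H]2OC(C)(C)O[C@@H]2/C=C(\C)C1 | intermediate
20 | ether 19 lithiated at the OCH2 carbon that is germacrane C6 (allyllithium) | [Li]C1/C=C(\C)[C@@H](O[Si](C)(C)C(C)(C)C)C/C=C(/C)[C@@H]2OC(C)(C)O[C@@H]2/C=C(\C)CO1 | intermediate
21 | (1(10)Z,4E,3S,6R,7S,8R,9S)-3-[(tert-butyldimethylsilyl)oxy]-8,9-(isopropylidenedioxy)germacra-1(10),4,11(12)-trien-6-ol | C=C(C)[C@H]1[C@H](O)/C=C(\C)[C@@H](O[Si](C)(C)C(C)(C)C)C/C=C(/C)[C@@H]2OC(C)(C)O[C@H]12 | intermediate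
22 | 21 hydroborated at C12: the 12-(9-borabicyclo[3.3.1]nonan-9-yl)-11,12-dihydro derivative (C11 epimers) | CC(CB1C2CCCC1CCC2)[C@H]1[C@H](O)/C=C(\C)[C@@H](O[Si](C)(C)C(C)(C)C)C/C=C(/C)[C@@H]2OC(C)(C)O[C@H]12 | intermediate
23 | (1(10)Z,4E,3S,6R,7S,8R,9S)-3-[(tert-butyldimethylsilyl)oxy]-8,9-(isopropylidenedioxy)germacra-1(10),4-diene-6,12-diol (C11 epimers) | CC(CO)[C@H]1[C@H](O)/C=C(\C)[C@@H](O[Si](C)(C)C(C)(C)C)C/C=C(/C)[C@@H]2OC(C)(C)O[C@H]12 | intermediate
24 | the C12 aldehyde of diol 23 (6-hydroxy-12-al; C11 epimers) | CC(C=O)[C@H]1[C@H](O)/C=C(\C)[C@@H](O[Si](C)(C)C(C)(C)C)C/C=C(/C)[C@@H]2OC(C)(C)O[C@H]12 | intermediate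
25 | the 6,12-lactol (cyclic hemiacetal) of aldehyde 24 | CC1C(O)O[C@@H]2/C=C(\C)[C@@H](O[Si](C)(C)C(C)(C)C)C/C=C(/C)[C@@H]3OC(C)(C)O[C@@H]3[C@@H]12 | intermediate
26 | (1(10)Z,4E,3S,6R,7S,8R,9S)-3-[(tert-butyldimethylsilyl)oxy]-8,9-(isopropylidenedioxy)germacra-1(10),4-dien-12,6-olide (C11 epimers) | CC1C(=O)O[C@@H]2/C=C(\C)[C@@H](O[Si](C)(C)C(C)(C)C)C/C=C(/C)[C@@H]3OC(C)(C)O[C@@H]3[C@@H]12 | intermediate
27 | the 11-(phenylselanyl) derivative of lactone 26 (selenium anti to H-7) | C[C@]1([Se]c3ccccc3)C(=O)O[C@@H]2/C=C(\C)[C@@H](O[Si](C)(C)C(C)(C)C)C/C=C(/C)[C@@H]3OC(C)(C)O[C@@H]3[C@@H]12 | intermediate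
28 | the selenoxide of selenide 27 | C[C@]1([Se](=O)c3ccccc3)C(=O)O[C@@H]2/C=C(\C)[C@@H](O[Si](C)(C)C(C)(C)C)C/C=C(/C)[C@@H]3OC(C)(C)O[C@@H]3[C@@H]12 | intermediate
29 | (1(10)Z,4E,3S,6R,7S,8R,9S)-3-[(tert-butyldimethylsilyl)oxy]-8,9-(isopropylidenedioxy)germacra-1(10),4,11(13)-trien-12,6-olide | C=C1C(=O)O[C@@H]2/C=C(\C)[C@@H](O[Si](C)(C)C(C)(C)C)C/C=C(/C)[C@@H]3OC(C)(C)O[C@@H]3[C@@H]12 | intermediate
30 | (1(10)Z,4E,3S,6R,7R,8R,9S)-3-[(tert-butyldimethylsilyl)oxy]-8,9-dihydroxygermacra-1(10),4,11(13)-trien-12,6-olide | C=C1C(=O)O[C@@H]2/C=C(\C)[C@@H](O[Si](C)(C)C(C)(C)C)C/C=C(/C)[C@H](O)[C@H](O)[C@@H]12 | intermediate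
31 | acetic anhydride | CC(=O)OC(C)=O | starting material
32 | (1(10)Z,4E,3S,6R,7R,8R,9S)-9-acetoxy-3-[(tert-butyldimethylsilyl)oxy]-8-hydroxygermacra-1(10),4,11(13)-trien-12,6-olide | C=C1C(=O)O[C@@H]2/C=C(\C)[C@@H](O[Si](C)(C)C(C)(C)C)C/C=C(/C)[C@H](OC(C)=O)[C@H](O)[C@@H]12 | intermediate
33 | angelic acid, (Z)-2-methylbut-2-enoic acid | C/C=C(/C)C(=O)O | starting material
34 | (1(10)Z,4E,3S,6R,7S,8R,9S)-9-acetoxy-8-(angeloyloxy)-3-[(tert-butyldimethylsilyl)oxy]germacra-1(10),4,11(13)-trien-12,6-olide | C=C1C(=O)O[C@@H]2/C=C(\C)[C@@H](O[Si](C)(C)C(C)(C)C)C/C=C(/C)[C@H](OC(C)=O)[C@H](OC(=O)/C(C)=C\C)[C@@H]12 | intermediate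
35 | CNP0265116.1, (1(10)Z,4E,3S,6R,7S,8R,9S)-9-acetoxy-8-(angeloyloxy)-3-hydroxygermacra-1(10),4,11(13)-trien-12,6-olide | C=C1C(=O)O[C@@H]2/C=C(\C)[C@@H](O)C/C=C(/C)[C@H](OC(C)=O)[C@H](OC(=O)/C(C)=C\C)[C@@H]12 | target

**Totals**
Total step count: 18. Longest linear sequence: 17 steps (from 1 through steps 1–5 and 7–18; step 6 is the one-step side branch from 9).

**Three steps most likely to fail**

Step 10 (one-pot macro-etherification). Bis-tosylation, oligomerisation or ionisation of the prenyl-type tosylate can beat closure of the 13-membered ring. The fallback differentiates the two termini before ring closure; it sets out from 12 and comes back at 19. Reduction of 12 with i-Bu2AlH gives the C6,C7-diol F1. The Corey–Kim reagent (N-chlorosuccinimide, Me2S, CH2Cl2, −20 °C) converts allylic but not saturated alcohols into chlorides and gives the C6 allylic chloride F2. Dess–Martin oxidation gives the chloro aldehyde F3, which is olefinated in the same pot with 13 to the chloro enoate F4. i-Bu2AlH at −78 °C gives the chloro alcohol F5, and NaH in THF at high dilution closes ether 19 by a directed intramolecular Williamson reaction.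

Step 11 ([2,3]-Wittig ring contraction). Lithiation could occur at the other ether CH2 (C12) or at the allylic C3–H or C9–H, and the transannular transition state may not give the 6,7-trans isomer cleanly. The fallback builds the same C6–C7 bond by an intramolecular Nozaki–Hiyama allylation; it sets out from 12 (oxidised to 14 as in step 8) and comes back at 21. Wittig reaction of 14 with 2-(triphenylphosphoranylidene)propanal gives the (E)-enal ester F6. NaBH4 with CeCl3·7H2O in MeOH reduces only the aldehyde to the allylic alcohol F7. MsCl, LiCl and 2,4,6-collidine in DMF give the allylic chloride F8. i-Bu2AlH reduces the tert-butyl ester to the C6 alcohol F9, and MnO2 gives the chloro enal F10. CrCl2 in THF at high dilution turns the C12 chloride into an allylchromium that adds through C7 to the C6 aldehyde in a chair transition state, giving the anti (6,7-trans) alcohol 21 with the bond-forming sites fixed by the halide and aldehyde positions.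

Step 16 (regioselective monoacetylation). Selectivity between O9 and O8 may be modest, and the hydroxy acetate 32 can suffer acetyl migration or translactonisation during the hot angeloylation. The fallback uses a bulky temporary silyl group to fix the order of acylation; it sets out from 30 and comes back at 34. Et3SiCl and imidazole in CH2Cl2 at −40 °C silylate the less hindered O9 to give the 9-O-triethylsilyl ether F11. Angeloylation of O8 under the conditions of step 17 gives the 8-angelate F12. HF·pyridine buffered with pyridine at 0 °C removes the triethylsilyl group but not the TBS ether and gives the 9-hydroxy 8-angelate F13. Ac2O, pyridine and 4-(dimethylamino)pyridine at 0 °C then acetylate O9 to give 34.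

**Further compounds**
F1 | step 10 | (2E,4S,6Z)-4-[(tert-butyldimethylsilyl)oxy]-7-[(4S,5R)-5-(hydroxymethyl)-2,2-dimethyl-1,3-dioxolan-4-yl]-3-methylocta-2,6-dien-1-ol | OC/C=C(\C)[C@@H](O[Si](C)(C)C(C)(C)C)C/C=C(/C)[C@@H]1OC(C)(C)O[C@@H]1CO
F2 | step 10 | diol F1 with the allylic C6 hydroxyl replaced by chlorine | ClC/C=C(\C)[C@@H](O[Si](C)(C)C(C)(C)C)C/C=C(/C)[C@@H]1OC(C)(C)O[C@@H]1CO
F3 | step 10 | the C7 aldehyde of chloride F2 | ClC/C=C(\C)[C@@H](O[Si](C)(C)C(C)(C)C)C/C=C(/C)[C@@H]1OC(C)(C)O[C@@H]1C=O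
F4 | step 10 | the (E)-2-methylpropenoate ethyl ester from F3 and 13 (C6 chloride) | ClC/C=C(\C)[C@@H](O[Si](C)(C)C(C)(C)C)C/C=C(/C)[C@@H]1OC(C)(C)O[C@@H]1/C=C(\C)C(=O)OCC
F5 | step 10 | diol 16 with the C6 hydroxyl replaced by chlorine (C12–OH free) | ClC/C=C(\C)[C@@H](O[Si](C)(C)C(C)(C)C)C/C=C(/C)[C@@H]1OC(C)(C)O[C@@H]1/C=C(\C)CO
F6 | step 11 | bis-enoate 15 with the ethyl ester replaced by an aldehyde (C12 enal and C6 tert-butyl ester) | CC(C)(C)OC(=O)/C=C(\C)[C@@H](O[Si](C)(C)C(C)(C)C)C/C=C(/C)[C@@H]1OC(C)(C)O[C@@H]1/C=C(\C)C=O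
F7 | step 11 | the C12 allylic alcohol from F6 (C6 tert-butyl ester kept) | CC(C)(C)OC(=O)/C=C(\C)[C@@H](O[Si](C)(C)C(C)(C)C)C/C=C(/C)[C@@H]1OC(C)(C)O[C@@H]1/C=C(\C)CO
F8 | step 11 | the C12 allylic chloride from F7 (C6 tert-butyl ester kept) | CC(C)(C)OC(=O)/C=C(\C)[C@@H](O[Si](C)(C)C(C)(C)C)C/C=C(/C)[C@@H]1OC(C)(C)O[C@@H]1/C=C(\C)CCl
F9 | step 11 | diol 16 with the C12 hydroxyl replaced by chlorine (C6–OH free) | OC/C=C(\C)[C@@H](O[Si](C)(C)C(C)(C)C)C/C=C(/C)[C@@H]1OC(C)(C)O[C@@H]1/C=C(\C)CCl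
F10 | step 11 | the C6 enal of F9 (C12 chloride) | O=C/C=C(\C)[C@@H](O[Si](C)(C)C(C)(C)C)C/C=C(/C)[C@@H]1OC(C)(C)O[C@@H]1/C=C(\C)CCl
F11 | step 16 | diol 30 as its 9-O-triethylsilyl ether (8-OH free) | C=C1C(=O)O[C@@H]2/C=C(\C)[C@@H](O[Si](C)(C)C(C)(C)C)C/C=C(/C)[C@H](O[Si](CC)(CC)CC)[C@H](O)[C@@H]12
F12 | step 16 | the 8-O-angeloyl 9-O-triethylsilyl derivative of 30 | C=C1C(=O)O[C@@H]2/C=C(\C)[C@@H](O[Si](C)(C)C(C)(C)C)C/C=C(/C)[C@H](O[Si](CC)(CC)CC)[C@H](OC(=O)/C(C)=C\C)[C@@H]12
F13 | step 16 | the 8-O-angeloyl 9-hydroxy derivative of 30 | C=C1C(=O)O[C@@H]2/C=C(\C)[C@@H](O[Si](C)(C)C(C)(C)C)C/C=C(/C)[C@H](O)[C@H](OC(=O)/C(C)=C\C)[C@@H]12
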